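**Plan**
- Retrosynthesis: the sulfate is kept as a 2,2,2-trichloroethyl diester and the 5- and 7-OH as benzyl ethers (all unmasked together). Then the O3–S bond is cut, then the C3–O bond, then the C2–C1' bond between pyranone ring C and the 4-methoxyphenyl ring B, and last O1–C2/C2–C3 of ring C.
- Forward: ring A is bought as phloroacetophenone, ring C is closed with an amide acetal, and ring B is joined at C2 by C–H zincation/Negishi coupling with 4-iodoanisole. C3 is then oxygenated through the 2,3-epoxide and sulfated, and one reductive step unmasks everything.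
- Enabling feature: C2–H of the γ-pyranone ring is bonded to ring oxygen O1 and vinylogous to the C4 carbonyl. Once C4=O is complexed by a Lewis acid it is the most acidic C–H of the 5,7-dialkoxychromone, so the heterocycle needs no halogen or boron handle.
- Joining before C3 oxygenation brings the 4'-O-methyl in with the aryl iodide and lets the sulfate-bearing oxygen be created later as the only free hydroxyl. The four oxygens are therefore never told apart by a selective reaction.
- Stereochemistry: the target is planar and has no stereocentre; the only sp3 centres of the route (a racemic epoxide) are transient.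

Key step: step 3

Remark: the target is achiral, so the compound itself is the "single enantiomer"; the free hydrogen sulfate as drawn is taken as the final form and is released from its ammonium salt only at the end.

**Step 1**
Reactants: 1 2',4',6'-trihydroxyacetophenone
Product: 2 1-[2,4-bis(benzyloxy)-6-hydroxyphenyl]ethan-1-one
Conditions: BnBr (2.1 equiv), K2CO3, DMF, 0 °C → rt
Reagents that add atoms: benzyl bromide, BrCc1ccccc1
Why: Williamson ether synthesis in which the 4-OH and one ortho OH are benzylated, while the remaining ortho hydroxyl, held in a hydrogen bond to the acetyl C=O, is the least nucleophilic and should stay free as the future ring oxygen O1.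

**Step 2**
Reactants: 2 1-[2,4-bis(benzyloxy)-6-hydroxyphenyl]ethan-1-one
Product: 4 5,7-bis(benzyloxy)-4H-chromen-4-one, via enaminone 3 (not isolated)
Conditions: Me2NCH(OMe)2, toluene, 100 °C; then 2 M HCl, CH2Cl2, 40 °C
Reagents that add atoms: N,N-dimethylformamide dimethyl acetal, COC(OC)N(C)C
Why: Condensation of the methyl ketone with the amide acetal gives the β-dimethylaminoenone, and acid then drives 6-endo-trig oxa-Michael addition of the free phenol and loss of dimethylamine (addition–elimination) to close the γ-pyranone ring.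

**Step 3**
Reactants: 4 5,7-bis(benzyloxy)-4H-chromen-4-one; 5 4-iodoanisole
Product: 7 5,7-bis(benzyloxy)-2-(4-methoxyphenyl)-4H-chromen-4-one, via bis(chromon-2-yl)zinc 6 (not isolated)
Conditions: TMP2Zn·2MgCl2·2LiCl (0.6 equiv), THF, −30 °C; then 5, Pd(dba)2 (3 mol%), P(2-furyl)3 (6 mol%), THF, 25 → 50 °C
Reagents that add atoms: none
Why: The MgCl2 carried by the bis-amide base binds C4=O (chelated by the 5-benzyloxy oxygen) and acidifies the pyranone C2–H next to O1, the TMP amide on zinc removes this proton to give the C2-zinc species 6, and Pd(0) then adds oxidatively to the C–I bond of 5, takes the chromonyl group from zinc and forms the C2–C1' bond by reductive elimination. The closest known reaction type is the C–H zincation of chromones with TMP-zinc amide bases followed by Negishi cross-coupling with aryl iodides, which converts 5,7-dialkoxychromones into flavones. No ring is closed and no stereocentre is formed. The step needs site selectivity for C2 over C3 (which would lead to the isoflavone) and over the A-ring C6–H and C8–H that lie between two oxygens; the Lewis-acid-complexed carbonyl steers the zinc amide to C2, and the low basicity of a zinc amide at −30 °C should leave the aryl C–H bonds and the benzylic CH2 groups untouched. It also needs the carbonyl and the pyranone ring to survive metalation, which the covalent C–Zn bond secures because it neither adds to C4=O nor opens the ring as a lithium species could.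

**Step 4**
Reactants: 7 5,7-bis(benzyloxy)-2-(4-methoxyphenyl)-4H-chromen-4-one
Product: 9 5,7-bis(benzyloxy)-3-hydroxy-2-(4-methoxyphenyl)-4H-chromen-4-one, via epoxide 8 (not isolated)
Conditions: DMDO (acetone solution), CH2Cl2, 0 °C → rt; evaporate; then TsOH·H2O (cat.), CH2Cl2, rt
Reagents that add atoms: dimethyldioxirane, CC1(C)OO1
Why: Dioxirane epoxidation of the C2=C3 enol-ether double bond, then acid-catalysed opening of the epoxide at C2 (cation stabilised by O1 and the p-anisyl ring) and loss of the C3 proton should give the 3-hydroxyflavone, the racemic epoxide centres being erased as the pyranone re-forms.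

**Step 5**
Reactants: 9 5,7-bis(benzyloxy)-3-hydroxy-2-(4-methoxyphenyl)-4H-chromen-4-one
Product: 10 5,7-bis(benzyloxy)-2-(4-methoxyphenyl)-4-oxo-4H-chromen-3-yl 2,2,2-trichloroethyl sulfate
Conditions: Cl3CCH2OSO2Cl, Et3N, DMAP, THF, 0 °C → rt
Reagents that add atoms: 2,2,2-trichloroethyl chlorosulfate, O=S(=O)(Cl)OCC(Cl)(Cl)Cl
Why: DMAP-assisted O-sulfonylation of the only free hydroxyl (the enolic 3-OH) by the chlorosulfate installs the sulfate as a neutral, chromatographable diester, so no choice among hydroxyls arises.

**Step 6**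
Reactants: 10 5,7-bis(benzyloxy)-2-(4-methoxyphenyl)-4-oxo-4H-chromen-3-yl 2,2,2-trichloroethyl sulfate
Product: 12 kaempferide 3-O-sulfate (5,7-dihydroxy-2-(4-methoxyphenyl)-4-oxo-4H-chromen-3-yl hydrogen sulfate), via ammonium salt 11 (not isolated)
Conditions: 10% Pd/C, HCO2NH4, MeOH/THF, rt; filter; then Dowex 50W (H+ form), MeOH/H2O, 0 °C, freeze-dry
Reagents that add atoms: none
Why: Pd-mediated reductive fragmentation of the trichloroethyl ester (C–Cl reduction, then β-elimination of the sulfate monoester anion) and transfer hydrogenolysis of both O-benzyl ethers should run under the same near-neutral conditions, which leave the aryl methyl ether, the C2=C3 bond and the S–O bonds intact, and brief cold cation exchange then protonates the sulfate.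

**Compound list**
1 | 2',4',6'-trihydroxyacetophenone | CC(=O)c1c(O)cc(O)cc1O | starting material
2 | 1-[2,4-bis(benzyloxy)-6-hydroxyphenyl]ethan-1-one | CC(=O)c1c(O)cc(OCc2ccccc2)cc1OCc1ccccc1 | intermediate
3 | (E)-1-[2,4-bis(benzyloxy)-6-hydroxyphenyl]-3-(dimethylamino)prop-2-en-1-one | CN(C)/C=C/C(=O)c1c(O)cc(OCc2ccccc2)cc1OCc1ccccc1 | intermediate (not isolated)
4 | 5,7-bis(benzyloxy)-4H-chromen-4-one | O=c1ccoc2cc(OCc3ccccc3)cc(OCc3ccccc3)c12 | intermediate
5 | 4-iodoanisole | COc1ccc(I)cc1 | starting material
6 | bis[5,7-bis(benzyloxy)-4-oxo-4H-chromen-2-yl]zinc (MgCl2/LiCl complex) | O=c1cc([Zn]c2cc(=O)c3c(OCc4ccccc4)cc(OCc4ccccc4)cc3o2)oc2cc(OCc3ccccc3)cc(OCc3ccccc3)c12 | intermediate (not isolated)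
7 | 5,7-bis(benzyloxy)-2-(4-methoxyphenyl)-4H-chromen-4-one | COc1ccc(-c2cc(=O)c3c(OCc4ccccc4)cc(OCc4ccccc4)cc3o2)cc1 | intermediate
8 | rac-5,7-bis(benzyloxy)-2-(4-methoxyphenyl)-2,3-epoxychroman-4-one | COc1ccc(C23OC2C(=O)c2c(OCc4ccccc4)cc(OCc4ccccc4)cc2O3)cc1 | intermediate (not isolated)
9 | 5,7-bis(benzyloxy)-3-hydroxy-2-(4-methoxyphenyl)-4H-chromen-4-one | COc1ccc(-c2oc3cc(OCc4ccccc4)cc(OCc4ccccc4)c3c(=O)c2O)cc1 | intermediate
10 | 5,7-bis(benzyloxy)-2-(4-methoxyphenyl)-4-oxo-4H-chromen-3-yl 2,2,2-trichloroethyl sulfate | COc1ccc(-c2oc3cc(OCc4ccccc4)cc(OCc4ccccc4)c3c(=O)c2OS(=O)(=O)OCC(Cl)(Cl)Cl)cc1 | intermediate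
11 | ammonium 5,7-dihydroxy-2-(4-methoxyphenyl)-4-oxo-4H-chromen-3-yl sulfate | COc1ccc(-c2oc3cc(O)cc(O)c3c(=O)c2OS(=O)(=O)[O-])cc1.[NH4+] | intermediate (not isolated)
12 | kaempferide 3-O-sulfate | COc1ccc(-c2oc3cc(O)cc(O)c3c(=O)c2OS(=O)(=O)O)cc1 | target

**Totals**
Total step count: 6. Longest linear sequence: 6 steps (1 → 12); 4-iodoanisole 5 enters in step 3.

**Steps most likely to fail**

Step 3. Deprotonation may be incomplete or may occur at C3 instead of C2, or the coupling of two electron-rich partners may be slow enough that the zinc species is simply protonated back. The fallback makes the same bond by conjugate addition instead of C–H metalation. Setting out from 4, Pd(II)-catalysed 1,4-addition of 4-methoxyphenylboronic acid (Pd(OCOCF3)2, 2,2'-bipyridine, AcOH/THF/H2O, 60 °C) should give racemic 5,7-bis(benzyloxy)-2-(4-methoxyphenyl)chroman-4-one F1. Dehydrogenation (I2 cat., DMSO, 120 °C) erases its stereocentre and brings the route back at 7.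

Step 4. Oxygen transfer to the electron-poor C2=C3 bond may be sluggish, with competing oxidation of the electron-rich rings or over-oxidation of the flavonol once it forms. The fallback replaces electrophilic oxygen transfer by deprotonation and boron oxidation. Setting out from 7, LDA (THF, −78 °C) should remove the C3 proton next to the carbonyl to give [5,7-bis(benzyloxy)-2-(4-methoxyphenyl)-4-oxo-4H-chromen-3-yl]lithium F2. Trimethyl borate would trap it as dimethyl [5,7-bis(benzyloxy)-2-(4-methoxyphenyl)-4-oxo-4H-chromen-3-yl]boronate F3, and H2O2/AcOH would oxidise the C–B bond, coming back to the route at 9.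

Step 6. The trichloroethyl group may be partly hydrodechlorinated to chloroethyl sulfate diesters that no longer fragment, chloride may poison the catalyst so that a benzyl ether stays on, or the sulfate may be lost under acid on the resin. The fallback does without a sulfate protecting group. Setting out from 9, sulfation with SO3·NEt3 (Et3N, DMF, 50 °C) should give triethylammonium 5,7-bis(benzyloxy)-2-(4-methoxyphenyl)-4-oxo-4H-chromen-3-yl sulfate F4. Hydrogenolysis of the benzyl ethers (H2, Pd/C, MeOH/THF, rt) would give triethylammonium 5,7-dihydroxy-2-(4-methoxyphenyl)-4-oxo-4H-chromen-3-yl sulfate F5, and brief cold H+ exchange brings the route back at 12.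

**Further compounds**
F1 | step 3 | rac-5,7-bis(benzyloxy)-2-(4-methoxyphenyl)chroman-4-one | COc1ccc(C2CC(=O)c3c(OCc4ccccc4)cc(OCc4ccccc4)cc3O2)cc1
F2 | step 4 | [5,7-bis(benzyloxy)-2-(4-methoxyphenyl)-4-oxo-4H-chromen-3-yl]lithium | [Li]c1c(-c2ccc(OC)cc2)oc2cc(OCc3ccccc3)cc(OCc3ccccc3)c2c1=O
F3 | step 4 | dimethyl [5,7-bis(benzyloxy)-2-(4-methoxyphenyl)-4-oxo-4H-chromen-3-yl]boronate | COB(OC)c1c(-c2ccc(OC)cc2)oc2cc(OCc3ccccc3)cc(OCc3ccccc3)c2c1=O
F4 | step 6 | triethylammonium 5,7-bis(benzyloxy)-2-(4-methoxyphenyl)-4-oxo-4H-chromen-3-yl sulfate | COc1ccc(-c2oc3cc(OCc4ccccc4)cc(OCc4ccccc4)c3c(=O)c2OS(=O)(=O)[O-])cc1.CC[NH+](CC)CC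
F5 | step 6 | triethylammonium 5,7-dihydroxy-2-(4-methoxyphenyl)-4-oxo-4H-chromen-3-yl sulfate | COc1ccc(-c2oc3cc(O)cc(O)c3c(=O)c2OS(=O)(=O)[O-])cc1.CC[NH+](CC)CC
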